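**Strategy.** The ten-membered ring is not cyclised but grown out of a six-membered one. A trans-decalin is built in which ring B (C1, C2, C7, C8, C9, C10; briarane numbering) carries an equatorial ethynyl carbinol at C2 and an equatorial allenyl group at C7; an anionic oxy-Cope shift then breaks C2–C7 and forms C4–C5. This single step delivers the 6/10 skeleton together with the C2 carbonyl, the Z-C3=C4 alkene, the C5 exo-methylene and an E-C6=C7 alkene for the chloro-lactone, while C1, C8, C9, C10, C11, C12, C17 and the C20 chloride have already been set on the rigid decalin, itself made by a quinone Diels–Alder reaction.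

Key step: step 22

Remarks on the chemistry (assumptions):
- Briarane numbering (C1–C20) is used for every intermediate; β is the face of the C1 methyl group (C15), α the opposite face.
- Quinone 3 and all reagents are taken as purchasable.
- The catalyst antipode in step 2 is taken to be the one that gives the 1S series; the mirror-image catalyst would give ent-4.
- The configuration at C6 in 20–26 and at the CHBr carbon of 24 is not controlled and is destroyed later; these centres are left undefined in the SMILES strings.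

Step 1
Reactants: 1 penta-1,4-dien-3-ol
Product: 2 (E)-5-chloropenta-1,3-diene
Conditions: conc. aq. HCl, 0 °C → rt
Reagents that add atoms: hydrogen chloride, Cl
Why: Allylic substitution with transposition through the pentadienyl cation should give the conjugated E-chlorodiene; no stereocentre is formed.

Step 2
Reactants: 2 (E)-5-chloropenta-1,3-diene; 3 2-methoxy-5-methyl-1,4-benzoquinone
Product: 4 cis-fused Diels–Alder adduct
Conditions: oxazaborolidinium triflimide from (R)-α,α-diphenylprolinol/o-tolylboroxine (20 mol %), CH2Cl2, −78 °C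
Reagents that add atoms: none
Why: Chiral Lewis acid catalysed endo Diels–Alder reaction in which the methyl-bearing C=C of 3 reacts (the methoxy-bearing one is a deactivated vinylogous ester), the unsubstituted diene terminus bonds to the methyl-bearing carbon (β to the activated C9 carbonyl and the less congested union) so that CH2Cl ends on C11, the endo rule sets C11–H cis to C10–H and C1–CH3, and the catalyst shields one quinone face so that quaternary C1 should form in the S series.

Step 3
Reactants: 4 cis-fused Diels–Alder adduct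
Product: 5 trans-fused enedione
Conditions: TsOH (anhydrous, cat.), benzene, 40 °C
Reagents that add atoms: none
Why: Acid-catalysed enolisation of the C9 ketone should equilibrate C10 to the more stable trans-fused enedione (classical cis-to-trans isomerisation of quinone adducts), and acid instead of base avoids alkylation of a C10 enolate by the γ-chloride.

Step 4
Reactants: 5 trans-fused enedione
Product: 6 9β-hydroxy-8-methoxy-7-en-2-one
Conditions: NaBH4, CeCl3·7H2O, MeOH/CH2Cl2, −78 °C
Reagents that add atoms: none
Why: Luche 1,2-reduction should take the C9 carbonyl before the C2 carbonyl (a deactivated vinylogous ester), with hydride arriving on the α face because the β face is blocked by the syn-axial C1 methyl (as in 11-oxo steroids), which gives the axial 9β-alcohol.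

Step 5
Reactants: 6 9β-hydroxy-8-methoxy-7-en-2-one
Product: 7 9β-TBS ether
Conditions: TBSOTf, 2,6-lutidine, CH2Cl2, −78 → 0 °C
Reagents that add atoms: tert-butyldimethylsilyl triflate, CC(C)(C)[Si](C)(C)OS(=O)(=O)C(F)(F)F
Why: Silylation of a hindered secondary alcohol with a silyl triflate; no stereocentre changes.

Step 6
Reactants: 7 9β-TBS ether
Product: 8 12α,13α-epoxide
Conditions: mCPBA, NaHCO3, CH2Cl2, 0 °C
Reagents that add atoms: 3-chloroperbenzoic acid, OOC(=O)c1cccc(Cl)c1
Why: Prilezhaev epoxidation of the only electron-rich alkene (C7=C8 is deactivated by the C2 carbonyl) should occur on the α face, anti to the homoallylic axial C1 methyl, as with Δ2-steroids.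

Step 7
Reactants: 8 12α,13α-epoxide
Product: 9 12α-hydroxy-13-ene
Conditions: Et2AlTMP (from 2,2,6,6-tetramethylpiperidine, n-BuLi, Et2AlCl), toluene, 0 °C
Reagents that add atoms: none
Why: Aluminium amide mediated syn-β-elimination (epoxide to allylic alcohol isomerisation) should be regioselective because only C14 carries a hydrogen syn to the epoxide oxygen (C11 has CH2Cl on that face), and C12 keeps its α-oxygen.

Step 8
Reactants: 9 12α-hydroxy-13-ene
Product: 10 11-(chloromethyl)-11,13-diene
Conditions: Martin sulfurane, CH2Cl2, 0 °C → rt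
Reagents that add atoms: none
Why: Martin sulfurane dehydration should proceed by anti elimination of the pseudo-axial 12α-oxysulfonium group and the axial 11β-hydrogen to give the conjugated diene.

Step 9
Reactants: 10 11-(chloromethyl)-11,13-diene
Product: 11 11α,12α-diol
Conditions: OsO4 (2 mol %), NMO, acetone/H2O, 0 °C
Reagents that add atoms: N-methylmorpholine N-oxide, C[N+]1([O-])CCOCC1; water, O
Why: Upjohn dihydroxylation should select the trisubstituted C11=C12 bond over the neopentylic cis-disubstituted C13=C14 bond and add on the α face (the β face is shielded by the C1 methyl and the 9β-silyloxy group), so that syn addition sets C11 (OH α, CH2Cl β) and C12 (OH α) together.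

Step 10
Reactants: 11 11α,12α-diol
Product: 12 11α,12α-acetonide
Conditions: 2,2-dimethoxypropane, PPTS (cat.), CH2Cl2, rt
Reagents that add atoms: 2,2-dimethoxypropane, COC(C)(C)OC
Why: Acid-catalysed transacetalisation onto the cis-diol; the acetal also keeps the C11 oxygen from closing onto C20 under later basic steps.

Step 11
Reactants: 12 11α,12α-acetonide; 13 lithium (trimethylsilyl)acetylide
Product: 15 2-alkynyl-2(7)-en-8-one, via lithium 2-alkoxide 14 (not isolated)
Conditions: 13, CeCl3, THF, −78 → 0 °C; then 1 M aq. HCl, THF, 0 °C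
Reagents that add atoms: water, O
Why: Stork–Danheiser sequence in which 1,2-addition to the only carbonyl (C2) is followed by enol ether hydrolysis and β-elimination of the tertiary carbinol, which moves the carbonyl to C8 and leaves the alkyne on C2 (the C2 centre of 14 is lost).

Step 12
Reactants: 15 2-alkynyl-2(7)-en-8-one
Product: 16 2α,7α-epoxy-8-ketone
Conditions: t-BuOOH (anhydrous, decane), DBU, CH2Cl2, 0 °C → rt
Reagents that add atoms: tert-butyl hydroperoxide, CC(C)(C)OO
Why: Weitz–Scheffer nucleophilic epoxidation in which the peroxide anion should add to the β-carbon C2 on the α face, anti to the adjacent axial C1 methyl (as with Δ1-3-oxo steroids), so that the new C2–O bond is α-axial and the alkynyl group β-equatorial.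

Step 13
Reactants: 16 2α,7α-epoxy-8-ketone
Product: 17 2α-hydroxy-8-ketone
Conditions: SmI2 (2.2 equiv), THF/MeOH, −90 °C
Reagents that add atoms: none
Why: Samarium diiodide reduction of an α,β-epoxy ketone cleaves the C7–O bond next to the ketyl and protonates the samarium enolate, which leaves the C2–O bond and its configuration untouched.

Step 14
Reactants: 17 2α-hydroxy-8-ketone; 18 3-(trimethylsilyl)propynal
Product: 21 C6 methyl carbonate, via dilithium alkoxide-enolate 19 (not isolated), via dilithium aldolate 20 (not isolated)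
Conditions: LDA (2.1 equiv), THF, −78 °C; 18; then ClCO2Me, −78 °C; AcOH quench
Reagents that add atoms: methyl chloroformate, COC(Cl)=O
Why: Aldol addition of the alkoxide–enolate dianion (enolisation toward C7, whose axial hydrogen is aligned, not toward the equatorial α-silyloxy C9–H) in which the aldehyde should attack C7 on the α face because the β face carries the syn-axial C1 methyl and C9 silyloxy groups, giving the equatorial side chain, after which the less hindered secondary aldolate oxygen is acylated in situ.

Step 15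
Reactants: 21 C6 methyl carbonate
Product: 22 9β-alcohol
Conditions: HF·pyridine, pyridine/THF, 0 °C → rt
Reagents that add atoms: none
Why: Fluoride cleavage of the silyl ether under non-basic conditions that should spare the β-carbonato ketone, the alkynylsilanes and the acetonide.

Step 16
Reactants: 22 9β-alcohol; 23 2-bromopropanoyl bromide
Product: 24 9-(2-bromopropanoate)
Conditions: pyridine, DMAP (cat.), CH2Cl2, −20 → 0 °C
Reagents that add atoms: none
Why: Acylation of the secondary alcohol with a reactive acyl bromide; the tertiary propargylic C2 alcohol should not react.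

Step 17
Reactants: 24 9-(2-bromopropanoate)
Product: 25 8α-hydroxy 19,9-lactone
Conditions: SmI2 (2.5 equiv), THF, −78 °C
Reagents that add atoms: none
Why: Samarium diiodide promoted intramolecular Reformatsky reaction in which the enolate tethered to the axial C9 oxygen can reach C8 only along the equatorial β trajectory (a γ-lactone fused at C8–C9 must be cis), so that the C8 hydroxyl becomes α-axial and C17 β-equatorial, while in the samarium-bridged C8–O–Sm–O=C19 transition state the C17 methyl should point away from the metal (trans to the C8 oxygen).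

Step 18
Reactants: 25 8α-hydroxy 19,9-lactone
Product: 26 bis(terminal alkyne) lactone
Conditions: AgNO3 (10 mol %), acetone/H2O/CH2Cl2, rt
Reagents that add atoms: none
Why: Silver-catalysed protodesilylation of both alkynylsilanes under neutral conditions that should leave the carbonate and the lactone intact.

Step 19
Reactants: 26 bis(terminal alkyne) lactone
Product: 27 7α-allenyl lactone
Conditions: Pd2(dba)3·CHCl3 (2.5 mol %), n-Bu3P (10 mol %), HCO2NH4, THF, 25 °C
Reagents that add atoms: none
Why: Palladium-catalysed formate hydrogenolysis of the propargylic carbonate (allenylpalladium formate, decarboxylation, reductive elimination at the alkyne terminus, i.e. SN2′ hydride delivery) should give the terminal allene, the ketone that would allow β-elimination being already gone.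

Step 20
Reactants: 27 7α-allenyl lactone
Product: 28 pyrrolidine amide 8α,9β-diol
Conditions: pyrrolidine, THF, 45 °C
Reagents that add atoms: pyrrolidine, C1CCNC1
Why: Aminolysis of the γ-lactone gives the tertiary amide, a carboxyl form that should neither enolise nor undergo retro-aldol cleavage in the basic key step, and frees the C9 hydroxyl.

Step 21
Reactants: 28 pyrrolidine amide 8α,9β-diol
Product: 29 9β-TBS ether (oxy-Cope substrate)
Conditions: TBSOTf (1.1 equiv), 2,6-lutidine, CH2Cl2, −78 °C
Reagents that add atoms: tert-butyldimethylsilyl triflate, CC(C)(C)[Si](C)(C)OS(=O)(=O)C(F)(F)F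
Why: Low-temperature silylation should select the secondary C9 alcohol over the two tertiary ones; a free C9 alkoxide would otherwise alkylate at C20 in step 22.

Step 22
Reactants: 29 9β-TBS ether (oxy-Cope substrate)
Product: 32 ring-expanded trienone, via dipotassium dialkoxide 30 (not isolated), via dipotassium allenolate 31 (not isolated)
Conditions: KH (4 equiv), 18-crown-6, THF, 0 °C → rt; then sat. aq. NH4Cl, −78 °C
Reagents that add atoms: none
Why: Proposed new method: deprotonation gives dialkoxide 30, whose C2 oxido group weakens the C2–C7 bond so that a [3,3] shift of the 3-oxido-1,5-enyne C4≡C3–C2(O⁻)–C7–C6=C5 (the ene is the inner double bond of the allene) breaks C2–C7 and forms C4–C5 to give the cyclic allenolate 31, which is protonated at C3 on work-up; the closest known reactions are the anionic oxy-Cope ring expansions of 1-alkynyl-2-vinylcycloalkanols to cycloalka-2,5-dienones and Cope rearrangements with an allene as the ene partner, while the alkynyl carbinol/allenyl pairing itself is untested. The ten-membered ring arises by four-atom ring expansion of ring B (six to ten) through a chair-like transition state in which both migrating arms are equatorial, not by an end-to-end cyclisation. No stereocentre is created, but three alkene units are: the equatorial C7–C8 bond stands anti to C5 in that transition state and becomes the E-C6=C7 alkene, the central allene carbon C5 ends as the exo-methylene carbon, and protonation of the allenolate on the side away from C5 should give the Z-enone. The step needs the gauche, trans-diequatorial relation of the arms that steps 12–14 install (β-equatorial ethynyl, α-equatorial allenyl), and it needs the shift to outrun base-induced allene isomerisation or alkoxide addition to the allene, for which the syn-diaxial C2/C8 dialkoxide repulsion and the relief of the C15-methyl/9-silyloxy syn-axial strain should help. All stereocentres of 29 other than C2 and C7 (both sp2 afterwards) are untouched.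

Step 23
Reactants: 32 ring-expanded trienone
Product: 33 (2S)-alcohol
Conditions: NaBH4, CeCl3·7H2O, MeOH, −78 °C
Reagents that add atoms: none
Why: Luche 1,2-reduction of the cross-conjugated dienone in which hydride should add to the C2 carbonyl on the side opposite the C1 methyl (the α face of ring A) in the conformer whose carbonyl oxygen points toward C14, giving the 2S alcohol; this facial preference is the least secure stereochemical call of the route.

Step 24
Reactants: 33 (2S)-alcohol
Product: 34 2,9-diol
Conditions: TBAF, THF, 0 °C → rt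
Reagents that add atoms: none
Why: Fluoride cleavage of the C9 silyl ether; no stereocentre changes.

Step 25
Reactants: 34 2,9-diol
Product: 35 2,9-diacetate
Conditions: Ac2O, pyridine, DMAP (cat.), CH2Cl2, 0 °C → rt
Reagents that add atoms: acetic anhydride, CC(=O)OC(C)=O
Why: Acetylation of the two secondary alcohols; the tertiary C8 hydroxyl should stay free for the next step.

Step 26
Reactants: 35 2,9-diacetate
Product: 36 6,7-epoxide
Conditions: VO(acac)2 (10 mol %), t-BuOOH, CH2Cl2, 0 °C → rt
Reagents that add atoms: tert-butyl hydroperoxide, CC(C)(C)OO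
Why: Vanadium-catalysed hydroxyl-directed epoxidation in which only C6=C7 is allylic to a free hydroxyl and the vanadate ester on O8 can reach the alkene only when the C8–C9 ring bond stands perpendicular on the opposite face, so that oxygen should be delivered to the face that gives the trans-epoxide whose C7–O bond has the configuration of the lactone oxygen of the target.

Step 27
Reactants: 36 6,7-epoxide
Product: 39 12-deacetyl target, via chlorohydrin amide 37 (not isolated), via lactone acetonide 38 (not isolated)
Conditions: pyridinium chloride (3 equiv), CH2Cl2, 0 °C; then 1 M aq. HCl/THF, 35 °C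
Reagents that add atoms: pyridinium chloride, c1cc[nH+]cc1.[Cl-]
Why: Chloride should open the vinyl epoxide at the allylic carbon C6 with inversion (SN2, C7 being shielded by the quaternary C8) to give the anti chlorohydrin, after which acid transfers the acyl group of the γ-hydroxy amide to O7 (lactonisation with retention at C7) and hydrolyses the acetonide.

Step 28
Reactants: 39 12-deacetyl target
Product: 40 CNP0435497.1
Conditions: Ac2O, pyridine, DMAP (cat.), CH2Cl2, 0 °C → rt
Reagents that add atoms: acetic anhydride, CC(=O)OC(C)=O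
Why: Acetylation of the remaining secondary (C12) alcohol, the tertiary C8 and C11 hydroxyls being inert under these conditions, should give the target.

**Compound list**

1 | penta-1,4-dien-3-ol | C=CC(O)C=C | starting material
2 | (E)-5-chloropenta-1,3-diene | C=C/C=C/CCl | intermediate
3 | 2-methoxy-5-methyl-1,4-benzoquinone | COC1=CC(=O)C(C)=CC1=O | starting material
4 | cis-fused Diels–Alder adduct (8-methoxy-7-ene-2,9-dione; C1-CH3, C10-H and C11-H β, 11α-CH2Cl) | O=C1[C@@]2(C)CC=C[C@@H](CCl)[C@H]2C(=O)C(OC)=C1 | intermediate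
5 | trans-fused enedione (10α-H epimer of 4) | O=C1[C@@]2(C)CC=C[C@@H](CCl)[C@@H]2C(=O)C(OC)=C1 | intermediate
6 | 9β-hydroxy-8-methoxy-7-en-2-one | O=C1[C@@]2(C)CC=C[C@@H](CCl)[C@@H]2[C@H](O)C(OC)=C1 | intermediate
7 | 9β-TBS ether | O=C1[C@@]2(C)CC=C[C@@H](CCl)[C@@H]2[C@H](O[Si](C)(C)C(C)(C)C)C(OC)=C1 | intermediate
8 | 12α,13α-epoxide | O=C1[C@@]2(C)C[C@H]3O[C@H]3[C@@H](CCl)[C@@H]2[C@H](O[Si](C)(C)C(C)(C)C)C(OC)=C1 | intermediate
9 | 12α-hydroxy-13-ene | O=C1[C@@]2(C)C=C[C@@H](O)[C@@H](CCl)[C@@H]2[C@H](O[Si](C)(C)C(C)(C)C)C(OC)=C1 | intermediate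
10 | 11-(chloromethyl)-11,13-diene | O=C1[C@@]2(C)C=CC=C(CCl)[C@@H]2[C@H](O[Si](C)(C)C(C)(C)C)C(OC)=C1 | intermediate
11 | 11α,12α-diol (11β-CH2Cl) | O=C1[C@@]2(C)C=C[C@@H](O)[C@](O)(CCl)[C@@H]2[C@H](O[Si](C)(C)C(C)(C)C)C(OC)=C1 | intermediate
12 | 11α,12α-acetonide | O=C1[C@@]2(C)C=C[C@H]3OC(C)(C)O[C@@]3(CCl)[C@@H]2[C@H](O[Si](C)(C)C(C)(C)C)C(OC)=C1 | intermediate
13 | lithium (trimethylsilyl)acetylide | [Li+].[C-]#C[Si](C)(C)C | starting material
14 | lithium 2-alkoxide (1,2-adduct at C2; configuration inconsequential, drawn for α attack) | [Li+].[O-][C@]1(C#C[Si](C)(C)C)[C@@]2(C)C=C[C@H]3OC(C)(C)O[C@@]3(CCl)[C@@H]2[C@H](O[Si](C)(C)C(C)(C)C)C(OC)=C1 | intermediate (not isolated)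
15 | 2-alkynyl-2(7)-en-8-one | O=C1C=C(C#C[Si](C)(C)C)[C@@]2(C)C=C[C@H]3OC(C)(C)O[C@@]3(CCl)[C@@H]2[C@@H]1O[Si](C)(C)C(C)(C)C | intermediate
16 | 2α,7α-epoxy-8-ketone | O=C1[C@H]2O[C@@]2(C#C[Si](C)(C)C)[C@@]4(C)C=C[C@H]3OC(C)(C)O[C@@]3(CCl)[C@@H]4[C@@H]1O[Si](C)(C)C(C)(C)C | intermediate
17 | 2α-hydroxy-8-ketone (2β-alkynyl) | O=C1C[C@](O)(C#C[Si](C)(C)C)[C@@]2(C)C=C[C@H]3OC(C)(C)O[C@@]3(CCl)[C@@H]2[C@@H]1O[Si](C)(C)C(C)(C)C | intermediate
18 | 3-(trimethylsilyl)propynal | O=CC#C[Si](C)(C)C | starting material
19 | dilithium alkoxide-enolate of 17 | [Li+].[Li+].[O-]C1=C[C@]([O-])(C#C[Si](C)(C)C)[C@@]2(C)C=C[C@H]3OC(C)(C)O[C@@]3(CCl)[C@@H]2[C@@H]1O[Si](C)(C)C(C)(C)C | intermediate (not isolated)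
20 | dilithium aldolate (7α side chain) | [Li+].[Li+].O=C1[C@@H](C([O-])C#C[Si](C)(C)C)[C@]([O-])(C#C[Si](C)(C)C)[C@@]2(C)C=C[C@H]3OC(C)(C)O[C@@]3(CCl)[C@@H]2[C@@H]1O[Si](C)(C)C(C)(C)C | intermediate (not isolated)
21 | C6 methyl carbonate | O=C1[C@@H](C(OC(=O)OC)C#C[Si](C)(C)C)[C@](O)(C#C[Si](C)(C)C)[C@@]2(C)C=C[C@H]3OC(C)(C)O[C@@]3(CCl)[C@@H]2[C@@H]1O[Si](C)(C)C(C)(C)C | intermediate
22 | 9β-alcohol | O=C1[C@@H](C(OC(=O)OC)C#C[Si](C)(C)C)[C@](O)(C#C[Si](C)(C)C)[C@@]2(C)C=C[C@H]3OC(C)(C)O[C@@]3(CCl)[C@@H]2[C@@H]1O | intermediate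
23 | 2-bromopropanoyl bromide | CC(Br)C(Br)=O | starting material
24 | 9-(2-bromopropanoate) | O=C1[C@@H](C(OC(=O)OC)C#C[Si](C)(C)C)[C@](O)(C#C[Si](C)(C)C)[C@@]2(C)C=C[C@H]3OC(C)(C)O[C@@]3(CCl)[C@@H]2[C@@H]1OC(=O)C(C)Br | intermediate
25 | 8α-hydroxy 19,9-lactone (cis-fused γ-lactone, C17 as in the target) | [C@H]1(C(OC(=O)OC)C#C[Si](C)(C)C)[C@](O)(C#C[Si](C)(C)C)[C@@]2(C)C=C[C@H]3OC(C)(C)O[C@@]3(CCl)[C@@H]2[C@@H]4OC(=O)[C@H](C)[C@]14O | intermediate
26 | bis(terminal alkyne) lactone | [C@H]1(C(OC(=O)OC)C#C)[C@](O)(C#C)[C@@]2(C)C=C[C@H]3OC(C)(C)O[C@@]3(CCl)[C@@H]2[C@@H]4OC(=O)[C@H](C)[C@]14O | intermediate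
27 | 7α-allenyl lactone | [C@H]1(C=C=C)[C@](O)(C#C)[C@@]2(C)C=C[C@H]3OC(C)(C)O[C@@]3(CCl)[C@@H]2[C@@H]4OC(=O)[C@H](C)[C@]14O | intermediate
28 | pyrrolidine amide 8α,9β-diol | [C@H]1(C=C=C)[C@](O)(C#C)[C@@]2(C)C=C[C@H]3OC(C)(C)O[C@@]3(CCl)[C@@H]2[C@H](O)[C@]1(O)[C@@H](C)C(=O)N4CCCC4 | intermediate
29 | 9β-TBS ether (oxy-Cope substrate: 2α-OH, 2β-ethynyl, 7α-allenyl) | [C@H]1(C=C=C)[C@](O)(C#C)[C@@]2(C)C=C[C@H]3OC(C)(C)O[C@@]3(CCl)[C@@H]2[C@H](O[Si](C)(C)C(C)(C)C)[C@]1(O)[C@@H](C)C(=O)N4CCCC4 | intermediate
30 | dipotassium 2,8-dialkoxide of 29 | [K+].[K+].[C@H]1(C=C=C)[C@]([O-])(C#C)[C@@]2(C)C=C[C@H]3OC(C)(C)O[C@@]3(CCl)[C@@H]2[C@H](O[Si](C)(C)C(C)(C)C)[C@]1([O-])[C@@H](C)C(=O)N4CCCC4 | intermediate (not isolated)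
31 | dipotassium allenolate 8-alkoxide (ten-membered ring, 6E) | [K+].[K+].C=C1C=C=C([O-])[C@@]2(C)C=C[C@H]3OC(C)(C)O[C@@]3(CCl)[C@@H]2[C@H](O[Si](C)(C)C(C)(C)C)[C@]([O-])([C@@H](C)C(=O)N4CCCC4)/C=C/1 | intermediate (not isolated)
32 | ring-expanded trienone (2-oxo, 3Z, 5(16)-ene, 6E) | C=C1/C=C\C(=O)[C@@]2(C)C=C[C@H]3OC(C)(C)O[C@@]3(CCl)[C@@H]2[C@H](O[Si](C)(C)C(C)(C)C)[C@](O)([C@@H](C)C(=O)N4CCCC4)/C=C/1 | intermediate
33 | (2S)-alcohol | C=C1/C=C\[C@H](O)[C@@]2(C)C=C[C@H]3OC(C)(C)O[C@@]3(CCl)[C@@H]2[C@H](O[Si](C)(C)C(C)(C)C)[C@](O)([C@@H](C)C(=O)N4CCCC4)/C=C/1 | intermediate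
34 | 2,9-diol | C=C1/C=C\[C@H](O)[C@@]2(C)C=C[C@H]3OC(C)(C)O[C@@]3(CCl)[C@@H]2[C@H](O)[C@](O)([C@@H](C)C(=O)N4CCCC4)/C=C/1 | intermediate
35 | 2,9-diacetate | C=C1/C=C\[C@H](OC(C)=O)[C@@]2(C)C=C[C@H]3OC(C)(C)O[C@@]3(CCl)[C@@H]2[C@H](OC(C)=O)[C@](O)([C@@H](C)C(=O)N4CCCC4)/C=C/1 | intermediate
36 | 6,7-epoxide (trans) | C=C1/C=C\[C@H](OC(C)=O)[C@@]2(C)C=C[C@H]3OC(C)(C)O[C@@]3(CCl)[C@@H]2[C@H](OC(C)=O)[C@](O)([C@@H](C)C(=O)N4CCCC4)[C@H]5O[C@H]15 | intermediate
37 | chlorohydrin amide (6-chloro-7-hydroxy) | C=C1/C=C\[C@H](OC(C)=O)[C@@]2(C)C=C[C@H]3OC(C)(C)O[C@@]3(CCl)[C@@H]2[C@H](OC(C)=O)[C@](O)([C@@H](C)C(=O)N4CCCC4)[C@@H](O)[C@H]1Cl | intermediate (not isolated)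
38 | lactone acetonide (19,7-lactone) | C=C1/C=C\[C@H](OC(C)=O)[C@@]2(C)C=C[C@H]3OC(C)(C)O[C@@]3(CCl)[C@@H]2[C@H](OC(C)=O)[C@]2(O)[C@@H](C)C(=O)O[C@H]2[C@H]1Cl | intermediate (not isolated)
39 | 12-deacetyl target | C=C1/C=C\[C@H](OC(C)=O)[C@@]2(C)C=C[C@@H](O)[C@](O)(CCl)[C@@H]2[C@H](OC(C)=O)[C@]2(O)[C@@H](C)C(=O)O[C@H]2[C@H]1Cl | intermediate
40 | CNP0435497.1 | C=C1/C=C\[C@H](OC(C)=O)[C@@]2(C)C=C[C@@H](OC(C)=O)[C@](O)(CCl)[C@@H]2[C@H](OC(C)=O)[C@]2(O)[C@@H](C)C(=O)O[C@H]2[C@H]1Cl | target

**Totals.** Total step count: 28. Longest linear sequence: 28 steps (1 → 40).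

**Steps most likely to fail**

Step 22 (key step, proposed new method). The sigmatropic shift may be outrun by base-induced isomerisation of the allene or by addition of the C8 alkoxide to it. The fallback keeps the disconnection but uses the precedented alkynyl/alkenyl anionic oxy-Cope and makes the exo-methylene afterwards. It sets out from 29: palladium(0)-catalysed addition of 4-methoxyphenol across the terminal allene double bond should give the (E)-3-(4-methoxyphenoxy)prop-1-enyl analogue of 29 F1. KH/18-crown-6 then effects the known ring expansion to the 5-[(4-methoxyphenoxy)methyl]-5,16-dihydro analogue of 32 F2. DBU removes the doubly activated C5 hydrogen and expels 4-methoxyphenoxide (vinylogous E1cB), which returns to the route at 32.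

Step 23. Hydride delivery to the C2 carbonyl may occur on the wrong face, because the conformation of the cross-conjugated macrocyclic dienone is not secured by any ring constraint. The fallback moves stereocontrol from the substrate to the reagent: Corey–Bakshi–Shibata reduction of 32 with the oxazaborolidine antipode that overrides the substrate bias, returning to the route at 33.

Step 27. Chloride may attack the vinyl epoxide in the SN2′ sense (at C16), or acyl transfer from the tertiary amide to O7 may lag behind ionisation of the allylic acetate. The fallback forms the C6–Cl and C7–O bonds together instead: from 35, chlorolactonisation of the γ,δ-unsaturated amide with 1,3-dichloro-5,5-dimethylhydantoin in wet acetonitrile (anti addition across the E-alkene through the O-cyclised iminium ether, then its hydrolysis) leads to 38, which re-enters step 27 at the aqueous acid stage.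

Further compounds
F1 | step 22 | (E)-3-(4-methoxyphenoxy)prop-1-enyl analogue of 29 | [C@H]1(/C=C/COc5ccc(OC)cc5)[C@](O)(C#C)[C@@]2(C)C=C[C@H]3OC(C)(C)O[C@@]3(CCl)[C@@H]2[C@H](O[Si](C)(C)C(C)(C)C)[C@]1(O)[C@@H](C)C(=O)N4CCCC4
F2 | step 22 | 5-[(4-methoxyphenoxy)methyl]-5,16-dihydro analogue of 32 (C5 configuration undefined) | C(Oc5ccc(OC)cc5)C1/C=C\C(=O)[C@@]2(C)C=C[C@H]3OC(C)(C)O[C@@]3(CCl)[C@@H]2[C@H](O[Si](C)(C)C(C)(C)C)[C@](O)([C@@H](C)C(=O)N4CCCC4)/C=C/1
F0 | step 23 | none | none
F0 | step 27 | none | none
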